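**Plan**

- Retrosynthesis: cut the C8–CHO bond (ortho-formylation of the 7-phenol), then the ring B bonds C1'–C2', C2'–C3' and C4'–C5' (benzannulation of a chroman-3-yl diazo enone with a methoxyalkyne), then the C3 side chain (diazo transfer, Wittig C=C), then O1–C2 and C3–C4 of the pyran ring (oxa-Michael/aldol).
- Enabling feature: ring B carries C2'–OH, C3'–prenyl and C4'–OMe in a row, with C5' and C6' unsubstituted and C1' bound to C3. This maps onto a ketene carbon (C2'), an ynol ether (C3', C4') and a vinyl unit (C5', C6', C1').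
- Forward order: ring A is bought (1); the pyran ring is fused on (step 2); C3 is set (step 4); the diazo enone arm is grown (steps 5–7); ring B is created (step 9); the C8 formyl group comes last (step 11).
- Stereochemistry: the single stereocentre C3 comes from Ru-catalysed asymmetric hydrogenation of chromene acid 5. It is never touched again; its descriptor alternates (S/R) only because substituent priorities change, ending as (3R) in 23.

Key step: step 9

Remark: the facial sense in step 4 is assigned by analogy with the hydrogenation of (E)-2-alkyl-2-alkenoic acids; if analysis of 6 shows the opposite sense, the (S)-ligand is used instead.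

**Route**

Step 1
Reactants: 1 2,4-dihydroxy-6-methoxybenzaldehyde
Product: 2 2-hydroxy-6-methoxy-4-(triisopropylsilyloxy)benzaldehyde
Conditions: TIPSCl (1.05 equiv), imidazole, DMF, 0 °C
Reagents that add atoms: triisopropylsilyl chloride, CC(C)[Si](Cl)(C(C)C)C(C)C
Why: Chemoselective O-silylation; the 2-OH is hydrogen-bonded to and flanked by the formyl group, so the more acidic, unhindered 4-OH should be silylated first.

Step 2
Reactants: 2 2-hydroxy-6-methoxy-4-(triisopropylsilyloxy)benzaldehyde; 3 acrolein
Product: 4 5-methoxy-7-(triisopropylsilyloxy)-2H-chromene-3-carbaldehyde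
Conditions: K2CO3, 1,4-dioxane, 80 °C
Reagents that add atoms: none
Why: Oxa-Michael addition of the phenoxide to acrolein followed by intramolecular aldol condensation onto the aryl aldehyde (the standard 2H-chromene-3-carbaldehyde annulation) forms O1–C2 and C3–C4, and the hindered silyl ether should tolerate anhydrous carbonate.

Step 3
Reactants: 4 5-methoxy-7-(triisopropylsilyloxy)-2H-chromene-3-carbaldehyde
Product: 5 5-methoxy-7-(triisopropylsilyloxy)-2H-chromene-3-carboxylic acid
Conditions: NaClO2, NaH2PO4, 2-methyl-2-butene (excess), t-BuOH/H2O, rt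
Reagents that add atoms: sodium chlorite, [Na+].[O-]Cl=O
Why: Pinnick oxidation converts the enal into the acid without touching the C3=C4 bond, the alkene scavenger intercepting HOCl before it can chlorinate the electron-rich ring.

Step 4
Reactants: 5 5-methoxy-7-(triisopropylsilyloxy)-2H-chromene-3-carboxylic acid
Product: 6 (3S)-5-methoxy-7-(triisopropylsilyloxy)chroman-3-carboxylic acid
Conditions: H2 (50 atm), Ru(OAc)2[(R)-H8-BINAP] (1 mol %), MeOH, rt
Reagents that add atoms: none
Why: Noyori-type carboxylate-directed asymmetric hydrogenation; the substrate binds ruthenium through its carboxylate and the atropisomeric bisphosphine selects the face of C3=C4 to which both hydrogens are delivered, fixing C3 as (S).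

Step 5
Reactants: 6 (3S)-5-methoxy-7-(triisopropylsilyloxy)chroman-3-carboxylic acid
Product: 7 [(3R)-5-methoxy-7-(triisopropylsilyloxy)chroman-3-yl]methanol
Conditions: BH3·SMe2, THF, 0 °C → rt; aqueous work-up
Reagents that add atoms: none
Why: Borane reduction of a carboxylic acid via the acyloxyborane is chemoselective and non-basic, so the aryl silyl ether and the C3 stereocentre should be untouched.

Step 6
Reactants: 7 [(3R)-5-methoxy-7-(triisopropylsilyloxy)chroman-3-yl]methanol; 8 1-(triphenylphosphoranylidene)propan-2-one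
Product: 10 (3E)-4-[(3R)-5-methoxy-7-(triisopropylsilyloxy)chroman-3-yl]but-3-en-2-one, via chroman-3-carbaldehyde 9 (not isolated)
Conditions: Dess–Martin periodinane, NaHCO3, CH2Cl2, 0 °C → rt; then 8, rt → 40 °C
Reagents that add atoms: none
Why: Dess–Martin oxidation followed in the same flask by Wittig olefination with a stabilised ylide should give the (E)-enone, the neutral ylide trapping the enolisable β-aryloxy aldehyde before it can epimerise or eliminate.

Step 7
Reactants: 10 (3E)-4-[(3R)-5-methoxy-7-(triisopropylsilyloxy)chroman-3-yl]but-3-en-2-one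
Product: 12 (3E)-1-diazo-4-[(3R)-5-methoxy-7-(triisopropylsilyloxy)chroman-3-yl]but-3-en-2-one, via trifluoroacetyl diketone 11 (not isolated)
Conditions: LiN(SiMe3)2, THF, −78 °C; CF3CO2CH2CF3; dilute HCl work-up, crude 11 taken on; then MsN3, Et3N, H2O, MeCN, rt
Reagents that add atoms: methanesulfonyl azide, CS(=O)(=O)N=[N+]=[N-]; 2,2,2-trifluoroethyl trifluoroacetate, O=C(OCC(F)(F)F)C(F)(F)F (trifluoroacetyl group of 11 only)
Why: Detrifluoroacetylative diazo transfer; kinetic deprotonation at the methyl group and Claisen acylation activate that carbon for diazo transfer from the sulfonyl azide, and the trifluoroacetyl group then leaves as the N-acylsulfonamide.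

Step 8
Reactants: 13 chloroacetaldehyde dimethyl acetal; 14 prenyl bromide (1-bromo-3-methylbut-2-ene)
Product: 16 1-methoxy-5-methylhex-4-en-1-yne, via sodium methoxyacetylide 15 (not isolated)
Conditions: NaNH2 (3 equiv), liquid NH3, −33 °C; then 14, Et2O; NH4Cl
Reagents that add atoms: sodium amide, [Na+].[NH2-] (sodium of 15 only)
Why: Twofold elimination (HCl, then MeOH) from the chloroacetal gives the methoxyacetylide, which should be alkylated at the primary carbon of the allylic bromide (acetylide SN2 alkylation), exactly three equivalents of amide leaving no base to isomerise the skipped enyne.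

Step 9
Reactants: 12 (3E)-1-diazo-4-[(3R)-5-methoxy-7-(triisopropylsilyloxy)chroman-3-yl]but-3-en-2-one; 16 1-methoxy-5-methylhex-4-en-1-yne
Product: 21 6-[(3R)-5-methoxy-7-(triisopropylsilyloxy)chroman-3-yl]-3-methoxy-2-(3-methylbut-2-en-1-yl)phenol, via vinylketene 17 (not isolated), via vinylcyclobutenone 18 (not isolated), via dienylketene 19 (not isolated), via cyclohexadienone 20 (not isolated)
Conditions: 16 (2.5 equiv), hν (300 nm, Pyrex), degassed ClCH2CH2Cl, rt; then 80 °C
Reagents that add atoms: none
Why: Irradiation expels N2 from 12 and the Wolff 1,2-shift moves the alkenyl group from the acyl carbon to the former diazo carbon (this creates C5'–C6') to give vinylketene 17; its ketene C=C adds the ynol ether 16 in a [2+2] cycloaddition forming C2'–C3' and C4'–C5' (18), the cyclobutenone opens by 4π electrocyclic cleavage to dienylketene 19, and 6π electrocyclisation forms C1'–C2' before dienone 20 tautomerises to the phenol. The closest known reaction type is the Danheiser benzannulation of α,β-unsaturated diazomethyl ketones with heteroatom-substituted alkynes under photochemical Wolff conditions. Ring B is closed by the disrotatory 6π electrocyclisation of 19 (ketene carbon onto the terminal alkene carbon), the four-membered ring of 18 being only transient. No stereocentre is created in 21: the sp3 centres of 18 and 20 are erased by ring opening and enolisation, and C3 stays (R) because the medium is neutral and C3 takes no part. The step needs the regiochemistry of the [2+2] event, which the polarisation of 16 secures (its nucleophilic prenyl-bearing carbon bonds to the electrophilic ketene carbon, so prenyl ends next to the new OH and OMe meta to it), and chemoselectivity for the triple bond over the prenyl alkene, which the far higher ketenophilicity of an ynol ether provides.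

Step 10
Reactants: 21 6-[(3R)-5-methoxy-7-(triisopropylsilyloxy)chroman-3-yl]-3-methoxy-2-(3-methylbut-2-en-1-yl)phenol
Product: 22 (3R)-3-[2-hydroxy-4-methoxy-3-(3-methylbut-2-en-1-yl)phenyl]-5-methoxychroman-7-ol
Conditions: Bu4NF, AcOH, THF, 0 °C
Reagents that add atoms: none
Why: Fluoride-mediated cleavage of the aryl silyl ether, buffered with acetic acid, should free the 7-phenol without affecting the prenyl group, the ring B phenol or C3.

Step 11
Reactants: 22 (3R)-3-[2-hydroxy-4-methoxy-3-(3-methylbut-2-en-1-yl)phenyl]-5-methoxychroman-7-ol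
Product: 23 (3R)-7-hydroxy-3-[2-hydroxy-4-methoxy-3-(3-methylbut-2-en-1-yl)phenyl]-5-methoxychroman-8-carbaldehyde
Conditions: MgCl2, Et3N, (CH2O)n, MeCN, reflux; cold dilute HCl work-up
Reagents that add atoms: paraformaldehyde, C=O (per formaldehyde unit)
Why: Magnesium-mediated ortho-formylation (Casnati–Skattebøl) delivers formaldehyde from the magnesium phenoxide to an ortho carbon only; the 2'-phenol has both ortho positions blocked, and of the two positions ortho to the 7-OH, C8 (next to the tied-back ring oxygen) should be preferred over C6, which is shielded by the methyl of the 5-OMe group.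

**Compound list**

1 | 2,4-dihydroxy-6-methoxybenzaldehyde | COc1cc(O)cc(O)c1C=O | starting material
2 | 2-hydroxy-6-methoxy-4-(triisopropylsilyloxy)benzaldehyde | COc1cc(O[Si](C(C)C)(C(C)C)C(C)C)cc(O)c1C=O | intermediate
3 | acrolein (prop-2-enal) | C=CC=O | starting material
4 | 5-methoxy-7-(triisopropylsilyloxy)-2H-chromene-3-carbaldehyde | O=CC1=Cc2c(OC)cc(O[Si](C(C)C)(C(C)C)C(C)C)cc2OC1 | intermediate
5 | 5-methoxy-7-(triisopropylsilyloxy)-2H-chromene-3-carboxylic acid | OC(=O)C1=Cc2c(OC)cc(O[Si](C(C)C)(C(C)C)C(C)C)cc2OC1 | intermediate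
6 | (3S)-5-methoxy-7-(triisopropylsilyloxy)chroman-3-carboxylic acid | OC(=O)[C@@H]1COc2cc(O[Si](C(C)C)(C(C)C)C(C)C)cc(OC)c2C1 | intermediate
7 | [(3R)-5-methoxy-7-(triisopropylsilyloxy)chroman-3-yl]methanol | OC[C@@H]1COc2cc(O[Si](C(C)C)(C(C)C)C(C)C)cc(OC)c2C1 | intermediate
8 | 1-(triphenylphosphoranylidene)propan-2-one | CC(=O)C=P(c1ccccc1)(c1ccccc1)c1ccccc1 | starting material
9 | (3S)-5-methoxy-7-(triisopropylsilyloxy)chroman-3-carbaldehyde | O=C[C@@H]1COc2cc(O[Si](C(C)C)(C(C)C)C(C)C)cc(OC)c2C1 | intermediate
10 | (3E)-4-[(3R)-5-methoxy-7-(triisopropylsilyloxy)chroman-3-yl]but-3-en-2-one | CC(=O)/C=C/[C@@H]1COc2cc(O[Si](C(C)C)(C(C)C)C(C)C)cc(OC)c2C1 | intermediate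
11 | (5E)-1,1,1-trifluoro-6-[(3R)-5-methoxy-7-(triisopropylsilyloxy)chroman-3-yl]hex-5-ene-2,4-dione | O=C(CC(=O)C(F)(F)F)/C=C/[C@@H]1COc2cc(O[Si](C(C)C)(C(C)C)C(C)C)cc(OC)c2C1 | intermediate
12 | (3E)-1-diazo-4-[(3R)-5-methoxy-7-(triisopropylsilyloxy)chroman-3-yl]but-3-en-2-one | [N-]=[N+]=CC(=O)/C=C/[C@@H]1COc2cc(O[Si](C(C)C)(C(C)C)C(C)C)cc(OC)c2C1 | intermediate
13 | chloroacetaldehyde dimethyl acetal (2-chloro-1,1-dimethoxyethane) | COC(CCl)OC | starting material
14 | prenyl bromide (1-bromo-3-methylbut-2-ene) | CC(C)=CCBr | starting material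
15 | sodium methoxyacetylide | [Na+].[C-]#COC | intermediate
16 | 1-methoxy-5-methylhex-4-en-1-yne | COC#CCC=C(C)C | intermediate
17 | (3E)-4-[(3R)-5-methoxy-7-(triisopropylsilyloxy)chroman-3-yl]buta-1,3-dien-1-one (vinylketene) | O=C=C/C=C/[C@@H]1COc2cc(O[Si](C(C)C)(C(C)C)C(C)C)cc(OC)c2C1 | intermediate
18 | 3-methoxy-4-{(E)-2-[(3R)-5-methoxy-7-(triisopropylsilyloxy)chroman-3-yl]ethenyl}-2-(3-methylbut-2-en-1-yl)cyclobut-2-en-1-one (both C4 epimers) | COC1=C(CC=C(C)C)C(=O)C1/C=C/[C@@H]3COc4cc(O[Si](C(C)C)(C(C)C)C(C)C)cc(OC)c4C3 | intermediate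
19 | (3E,5E)-3-methoxy-6-[(3R)-5-methoxy-7-(triisopropylsilyloxy)chroman-3-yl]-2-(3-methylbut-2-en-1-yl)hexa-1,3,5-trien-1-one (dienylketene; ketene carbon and C5 cis across C3=C4) | O=C=C(CC=C(C)C)/C(OC)=C\C=C\[C@@H]1COc2cc(O[Si](C(C)C)(C(C)C)C(C)C)cc(OC)c2C1 | intermediate
20 | 3-methoxy-6-[(3R)-5-methoxy-7-(triisopropylsilyloxy)chroman-3-yl]-2-(3-methylbut-2-en-1-yl)cyclohexa-2,4-dien-1-one (both C6 epimers) | COC1=C(CC=C(C)C)C(=O)C(C=C1)[C@@H]3COc4cc(O[Si](C(C)C)(C(C)C)C(C)C)cc(OC)c4C3 | intermediate
21 | 6-[(3R)-5-methoxy-7-(triisopropylsilyloxy)chroman-3-yl]-3-methoxy-2-(3-methylbut-2-en-1-yl)phenol | COc1ccc([C@@H]2COc3cc(O[Si](C(C)C)(C(C)C)C(C)C)cc(OC)c3C2)c(O)c1CC=C(C)C | intermediate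
22 | (3R)-3-[2-hydroxy-4-methoxy-3-(3-methylbut-2-en-1-yl)phenyl]-5-methoxychroman-7-ol | COc1ccc([C@@H]2COc3cc(O)cc(OC)c3C2)c(O)c1CC=C(C)C | intermediate
23 | (3R)-7-hydroxy-3-[2-hydroxy-4-methoxy-3-(3-methylbut-2-en-1-yl)phenyl]-5-methoxychroman-8-carbaldehyde | COc1ccc([C@@H]2COc3c(C=O)c(O)cc(OC)c3C2)c(O)c1CC=C(C)C | target

**Step count and risks**

Total steps: 11. Longest linear sequence: 10 steps (1 → 23 through steps 1–7 and 9–11); step 8 is a one-step side branch.

Most likely to fail:

1. Step 9. The vinylketene may be consumed by dimerisation, or the photolysis may be starved of light by the absorbing chroman and phenol chromophores, before the ketene meets 16. The fallback sets out from 12 and no longer generates the ketene photochemically. Silver-promoted Wolff rearrangement of 12 with water as the trap (PhCO2Ag, Et3N, THF/H2O, sonication) should give (3E)-4-[(3R)-5-methoxy-7-(triisopropylsilyloxy)chroman-3-yl]but-3-enoic acid F1. Oxalyl chloride with catalytic DMF in CH2Cl2 should convert it into (3E)-4-[(3R)-5-methoxy-7-(triisopropylsilyloxy)chroman-3-yl]but-3-enoyl chloride F2. Slow syringe-pump addition of F2 to 16 and Et3N in toluene at 80 °C, in the dark, generates the vinylketene by dehydrochlorination at a low stationary concentration. The fallback comes back to the route at 17, which is expected to continue through 18, 19 and 20 to 21.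

2. Step 11. Formylation at C6 may compete with formylation at C8, both carbons being ortho to the 7-OH. The fallback sets out from 22 and replaces electrophilic substitution by directed ortho-metalation. MOMCl and iPr2NEt in CH2Cl2 should protect both phenols to give (3R)-5-methoxy-7-(methoxymethoxy)-3-[4-methoxy-2-(methoxymethoxy)-3-(3-methylbut-2-en-1-yl)phenyl]chroman F3. n-BuLi/TMEDA in THF (−78 → 0 °C) should lithiate C8, where the acetal oxygen and the in-plane lone pair of the ring oxygen converge; C6 is screened by the 5-OMe methyl and the 2'-acetal has no ortho hydrogen. A DMF quench gives (3R)-5-methoxy-7-(methoxymethoxy)-3-[4-methoxy-2-(methoxymethoxy)-3-(3-methylbut-2-en-1-yl)phenyl]chroman-8-carbaldehyde F4. Dilute HCl in MeOH at room temperature removes both acetals, and the fallback comes back to the route at 23.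

3. Step 4. Facial selectivity may be insufficient on this electron-rich cyclic β-aryl acrylic acid. The fallback sets out from 5 and replaces asymmetric catalysis by an auxiliary-based resolution. Hydrogenation over Pd/C (H2, EtOAc, rt) should give racemic 5-methoxy-7-(triisopropylsilyloxy)chroman-3-carboxylic acid F5. Activation as the mixed pivalic anhydride and N-acylation of (S)-4-benzyl-1,3-oxazolidin-2-one (PivCl, Et3N, LiCl, THF) gives two diastereomeric imides separable on silica: (4S)-4-benzyl-3-{[(3S)-5-methoxy-7-(triisopropylsilyloxy)chroman-3-yl]carbonyl}-1,3-oxazolidin-2-one F6 and its (3R)-chromanyl diastereomer, (4S)-4-benzyl-3-{[(3R)-5-methoxy-7-(triisopropylsilyloxy)chroman-3-yl]carbonyl}-1,3-oxazolidin-2-one F7. Reduction of F6 with LiBH4 in wet THF releases the auxiliary, and the fallback comes back to the route at 7.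

**Further compounds**

F1 | step 9 | (3E)-4-[(3R)-5-methoxy-7-(triisopropylsilyloxy)chroman-3-yl]but-3-enoic acid | OC(=O)C/C=C/[C@@H]1COc2cc(O[Si](C(C)C)(C(C)C)C(C)C)cc(OC)c2C1
F2 | step 9 | (3E)-4-[(3R)-5-methoxy-7-(triisopropylsilyloxy)chroman-3-yl]but-3-enoyl chloride | ClC(=O)C/C=C/[C@@H]1COc2cc(O[Si](C(C)C)(C(C)C)C(C)C)cc(OC)c2C1
F3 | step 11 | (3R)-5-methoxy-7-(methoxymethoxy)-3-[4-methoxy-2-(methoxymethoxy)-3-(3-methylbut-2-en-1-yl)phenyl]chroman | COc1ccc([C@@H]2COc3cc(OCOC)cc(OC)c3C2)c(OCOC)c1CC=C(C)C
F4 | step 11 | (3R)-5-methoxy-7-(methoxymethoxy)-3-[4-methoxy-2-(methoxymethoxy)-3-(3-methylbut-2-en-1-yl)phenyl]chroman-8-carbaldehyde | COc1ccc([C@@H]2COc3c(C=O)c(OCOC)cc(OC)c3C2)c(OCOC)c1CC=C(C)C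
F5 | step 4 | racemic 5-methoxy-7-(triisopropylsilyloxy)chroman-3-carboxylic acid | OC(=O)C1COc2cc(O[Si](C(C)C)(C(C)C)C(C)C)cc(OC)c2C1
F6 | step 4 | (4S)-4-benzyl-3-{[(3S)-5-methoxy-7-(triisopropylsilyloxy)chroman-3-yl]carbonyl}-1,3-oxazolidin-2-one | O=C([C@@H]1COc2cc(O[Si](C(C)C)(C(C)C)C(C)C)cc(OC)c2C1)N3[C@@H](Cc4ccccc4)COC3=O
F7 | step 4 | (4S)-4-benzyl-3-{[(3R)-5-methoxy-7-(triisopropylsilyloxy)chroman-3-yl]carbonyl}-1,3-oxazolidin-2-one | O=C([C@H]1COc2cc(O[Si](C(C)C)(C(C)C)C(C)C)cc(OC)c2C1)N3[C@@H](Cc4ccccc4)COC3=O
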